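**Retrosynthetic overview**

1. Ring C is opened first: the O1–C2 bond is made last by a Mitsunobu closure of an (R)-benzylic alcohol onto the C8a phenol, with inversion to (2S). The furan ring (O1'–C2') comes from cyclodehydration of a C2' ketone with the ring D phenol next to the side chain.
2. The route rests on ring A: its oxygens at C5, C7 and C8a alternate with the carbons C4a, C6 and C8, C8 carries C2' at the ketone level and only O5 is methylated. Ring A is therefore an acylphloroglucinol (a folded tetraketide) and is disconnected at C8–C8a by a Claisen (Dieckmann-type) condensation of a methyl 3-methoxy-5,7-dioxooct-2-enoate whose enol ether already holds the O5 methyl group.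
3. That chain comes from the dianion of a 3-methoxy-5-oxohex-2-enoate and the ring D arylacetaldehyde (aldol addition, then oxidation). The enoate comes from methyl acetoacetate, the silyl ether of (R)-3-chloro-1-phenylpropan-1-ol and N-methoxy-N-methylacetamide.
4. Ring D is bought as 2,4,6-trihydroxybenzaldehyde: the formyl group is reduced to the methyl group and the two-carbon side chain is set by an aromatic Claisen rearrangement ortho to the one free phenol.
5. Order of ring formation: ring D (purchased), ring A (step 14), furan ring (step 15), ring C (step 17).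

Key step: step 14

Remark: both ring D oxygens that end as hydroxyl or furan oxygen are carried as methoxymethyl (MOM) ethers, so one acid step unveils them and no benzyl ether or hydrogenolysis is needed; ring D is therefore built from 2,4,6-trihydroxybenzaldehyde, whose hydrogen-bonded hydroxyl group fixes the substitution pattern.

**Route**

Step 1
Reactants: 1 (R)-3-chloro-1-phenylpropan-1-ol
Product: 2 (R)-tert-butyl(3-chloro-1-phenylpropoxy)diphenylsilane
Conditions: TBDPSCl, imidazole, DMF, rt
Reagents that add atoms: tert-butyl(chloro)diphenylsilane CC(C)(C)[Si](Cl)(c1ccccc1)c1ccccc1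
Why: Silyl ether formation on a secondary alcohol, which leaves the stereocentre untouched and gives a group that should survive amide bases, methoxide and the later mild acid step.

Step 2
Reactants: 2 (R)-tert-butyl(3-chloro-1-phenylpropoxy)diphenylsilane
Product: 3 (R)-tert-butyl(3-iodo-1-phenylpropoxy)diphenylsilane
Conditions: NaI, acetone, reflux
Reagents that add atoms: sodium iodide [Na+].[I-]
Why: Finkelstein halide exchange at the primary carbon, driven by precipitation of NaCl, gives the better alkylating agent.

Step 3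
Reactants: 3 (R)-tert-butyl(3-iodo-1-phenylpropoxy)diphenylsilane; 4 methyl acetoacetate
Product: 5 methyl (5R)-2-acetyl-5-(tert-butyldiphenylsilyloxy)-5-phenylpentanoate (both C2 epimers)
Conditions: NaH, THF/DMF, 0 °C; then 3, 60 °C
Reagents that add atoms: none
Why: Acetoacetic ester alkylation, in which the sodium enolate of 4 (in excess, to suppress dialkylation) displaces the primary iodide by SN2 at carbon; the new C2 centre need not be controlled because it becomes sp2 in step 4.

Step 4
Reactants: 5 methyl (5R)-2-acetyl-5-(tert-butyldiphenylsilyloxy)-5-phenylpentanoate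
Product: 6 methyl (2E)-2-[(3R)-3-(tert-butyldiphenylsilyloxy)-3-phenylpropyl]-3-methoxybut-2-enoate
Conditions: NaH, HMPA, 0 °C; Me2SO4, rt
Reagents that add atoms: dimethyl sulfate COS(=O)(=O)OC
Why: O-Alkylation of a β-keto ester enolate, in which the dissociated, W-shaped sodium enolate in HMPA should be attacked at oxygen by the hard electrophile (C-methylation would have to build a quaternary carbon) to give mainly the E enol ether with the ester cis to the C4 methyl group; minor Z isomer and C-methylated ester are removed by chromatography.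

Step 5
Reactants: 6 methyl (2E)-2-[(3R)-3-(tert-butyldiphenylsilyloxy)-3-phenylpropyl]-3-methoxybut-2-enoate; 7 N-methoxy-N-methylacetamide
Product: 8 methyl (2E)-2-[(3R)-3-(tert-butyldiphenylsilyloxy)-3-phenylpropyl]-3-methoxy-5-oxohex-2-enoate
Conditions: LiN(i-Pr)2, THF, −78 °C; then 7, −78 to −40 °C; AcOH, −78 °C
Reagents that add atoms: none
Why: Vinylogous Claisen-type acylation, in which the base removes a proton from the C4 methyl group cis to the ester and the lithium dienolate is acylated at C4 (the alpha carbon is blocked by the alkyl chain) by the Weinreb amide, whose chelated tetrahedral adduct keeps the ketone masked until the cold quench so that neither double acylation nor lactonisation to a pyranone occurs in the flask.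

Step 6
Reactants: 9 2,4,6-trihydroxybenzaldehyde
Product: 10 2-hydroxy-4,6-bis(methoxymethoxy)benzaldehyde
Conditions: MOMCl (2.1 equiv), i-Pr2NEt, CH2Cl2, 0 °C to rt
Reagents that add atoms: chloromethyl methyl ether COCCl
Why: Williamson-type ether formation, in which the para hydroxyl and one of the two equivalent ortho hydroxyls are alkylated while the last ortho hydroxyl is held back by its hydrogen bond to the aldehyde, so a single bis-ether should form.

Step 7
Reactants: 10 2-hydroxy-4,6-bis(methoxymethoxy)benzaldehyde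
Product: 12 3,5-bis(methoxymethoxy)-2-methylphenol, via ethyl aryl carbonate 11 (not isolated)
Conditions: ClCO2Et, Et3N, THF, 0 °C; then NaBH4, H2O, 0 °C to rt
Reagents that add atoms: none
Why: Reductive deoxygenation of a salicylaldehyde through an ortho-quinone methide, in which NaBH4 reduces the aldehyde of the carbonate, the carbonate shifts to the benzylic oxygen and leaves, and the quinone methide takes up a second hydride to give a phenol with only one free ortho position.

Step 8
Reactants: 12 3,5-bis(methoxymethoxy)-2-methylphenol; 13 allyl bromide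
Product: 14 1-(allyloxy)-3,5-bis(methoxymethoxy)-2-methylbenzene
Conditions: K2CO3, acetone, reflux
Reagents that add atoms: none
Why: Williamson ether synthesis on the only free phenol.

Step 9
Reactants: 14 1-(allyloxy)-3,5-bis(methoxymethoxy)-2-methylbenzene
Product: 15 2-allyl-3,5-bis(methoxymethoxy)-6-methylphenol
Conditions: N,N-diethylaniline, 190 °C
Reagents that add atoms: none
Why: Aromatic Claisen rearrangement ([3,3]-sigmatropic), in which the allyl group is delivered to the one ortho carbon that carries hydrogen and the dienone tautomerises to the phenol, while the para position between two MOM ethers is reached only by the slower detour over the methyl-bearing ortho carbon.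

Step 10
Reactants: 15 2-allyl-3,5-bis(methoxymethoxy)-6-methylphenol
Product: 16 1-allyl-2-methoxy-4,6-bis(methoxymethoxy)-3-methylbenzene
Conditions: MeI, K2CO3, DMF, rt
Reagents that add atoms: iodomethane CI
Why: Williamson methylation of the hindered phenol, which sets the one methoxy group of ring D between the methyl group and the side chain.

Step 11
Reactants: 16 1-allyl-2-methoxy-4,6-bis(methoxymethoxy)-3-methylbenzene
Product: 18 2-[2-methoxy-4,6-bis(methoxymethoxy)-3-methylphenyl]acetaldehyde, via 1,2-diol 17 (not isolated)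
Conditions: OsO4 (cat.), NaIO4, 2,6-lutidine, dioxane/H2O, rt
Reagents that add atoms: osmium tetroxide O=[Os](=O)(=O)=O (catalytic); sodium periodate [Na+].[O-]I(=O)(=O)=O (terminal oxidant); water O
Why: Lemieux–Johnson oxidation, in which catalytic OsO4 dihydroxylates the terminal alkene and NaIO4 cleaves the diol and regenerates OsO4 under near-neutral conditions that leave the MOM ethers and the electron-rich ring alone; the aldehyde is used crude.

Step 12
Reactants: 8 methyl (2E)-2-[(3R)-3-(tert-butyldiphenylsilyloxy)-3-phenylpropyl]-3-methoxy-5-oxohex-2-enoate; 18 2-[2-methoxy-4,6-bis(methoxymethoxy)-3-methylphenyl]acetaldehyde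
Product: 19 methyl (2E)-2-[(3R)-3-(tert-butyldiphenylsilyloxy)-3-phenylpropyl]-7-hydroxy-3-methoxy-8-[2-methoxy-4,6-bis(methoxymethoxy)-3-methylphenyl]-5-oxooct-2-enoate (both C7 epimers)
Conditions: LiN(i-Pr)2 (2.2 equiv), THF, −78 °C; then 18, −78 °C; AcOH, −78 °C
Reagents that add atoms: none
Why: Aldol addition of a dicarbonyl-type dianion (Weiler type), in which the first equivalent of base removes the acidic C4 proton, the second the C6 methyl proton, and the aldehyde reacts at the more basic terminal carbon C6; at −78 °C addition should outrun proton transfer from the aldehyde, and the C7 configuration is irrelevant because it is oxidised next.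

Step 13
Reactants: 19 methyl (2E)-2-[(3R)-3-(tert-butyldiphenylsilyloxy)-3-phenylpropyl]-7-hydroxy-3-methoxy-8-[2-methoxy-4,6-bis(methoxymethoxy)-3-methylphenyl]-5-oxooct-2-enoate
Product: 20 methyl (2E)-2-[(3R)-3-(tert-butyldiphenylsilyloxy)-3-phenylpropyl]-3-methoxy-8-[2-methoxy-4,6-bis(methoxymethoxy)-3-methylphenyl]-5,7-dioxooct-2-enoate
Conditions: Dess–Martin periodinane (1.1 equiv), CH2Cl2, 0 °C to rt
Reagents that add atoms: none
Why: Dess–Martin oxidation of the β-hydroxy ketone to the 1,3-diketone under conditions that spare silyl ether, MOM ethers and enol ether, with only a slight excess so that the activated C6 methylene is not oxidised further.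

Step 14
Reactants: 20 methyl (2E)-2-[(3R)-3-(tert-butyldiphenylsilyloxy)-3-phenylpropyl]-3-methoxy-8-[2-methoxy-4,6-bis(methoxymethoxy)-3-methylphenyl]-5,7-dioxooct-2-enoate
Product: 21 1-{3-[(3R)-3-(tert-butyldiphenylsilyloxy)-3-phenylpropyl]-2,6-dihydroxy-4-methoxyphenyl}-2-[2-methoxy-4,6-bis(methoxymethoxy)-3-methylphenyl]ethanone
Conditions: Mg(OMe)2 (4 equiv), MeOH, reflux; then cold 1 M HCl
Reagents that add atoms: none
Why: Mg(OMe)2 turns the 5,7-diketone into its magnesium-chelated enolate, whose carbon C6 adds to the ester carbonyl C1 (held cis to C4 by the E enol ether); methoxide is expelled and two enolisations give the arene, chain atoms C1, C2, C3, C4, C5 and C6 becoming C8a, C4a, C5, C6, C7 and C8 of ring A with O5 already methylated. The closest known reaction type is the biomimetic Claisen (Dieckmann-type) cyclisation of 3,5,7-tricarbonyl esters and of 6-(2-oxoalkyl)-4-methoxy-2-pyranones to acylphloroglucinols with Mg(OMe)2. Ring A closes in a 6-exo-trig mode (enolate carbon onto the ester carbonyl carbon). No stereocentre is formed, and the remote (R) silyloxy carbon carries no acidic hydrogen. The step needs C-acylation at C6 to prevail over O-acylation to the 4-methoxy-2-pyranone and over attack by the benzylic carbon C8: chelation of the 1,3-diketonate places the nucleophile at C6, any pyranone is reopened by methoxide and returns to the same enolate, and the aldol (orsellinate) mode is closed because C2 is fully substituted and could not aromatise. Any Z enol ether should equilibrate with the E isomer through the C4 dienolate under the same conditions.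

Step 15
Reactants: 21 1-{3-[(3R)-3-(tert-butyldiphenylsilyloxy)-3-phenylpropyl]-2,6-dihydroxy-4-methoxyphenyl}-2-[2-methoxy-4,6-bis(methoxymethoxy)-3-methylphenyl]ethanone
Product: 23 2-{3-[(3R)-3-(tert-butyldiphenylsilyloxy)-3-phenylpropyl]-2,6-dihydroxy-4-methoxyphenyl}-4-methoxy-5-methyl-1-benzofuran-6-ol, via MOM-free phenolic ketone 22 (not isolated)
Conditions: HCl (1 M in MeOH), 40 °C
Reagents that add atoms: none
Why: Acid-catalysed acetal methanolysis removes both MOM groups, after which the ring D phenol next to the side chain adds to the C2' ketone (5-exo-trig hemiketal) and loses water to give the aromatic furan (cyclodehydration of a 2-hydroxybenzyl ketone); the other ortho oxygen of ring D is a methyl ether, so only one benzofuran can form, and the silyl ether with its stereocentre should survive the mild acid.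

Step 16
Reactants: 23 2-{3-[(3R)-3-(tert-butyldiphenylsilyloxy)-3-phenylpropyl]-2,6-dihydroxy-4-methoxyphenyl}-4-methoxy-5-methyl-1-benzofuran-6-ol
Product: 24 2-{2,6-dihydroxy-3-[(3R)-3-hydroxy-3-phenylpropyl]-4-methoxyphenyl}-4-methoxy-5-methyl-1-benzofuran-6-ol
Conditions: Bu4NF, AcOH, THF, rt to 45 °C
Reagents that add atoms: none
Why: Fluoride-induced desilylation, buffered with acetic acid so that the electron-rich phenols are not kept as phenoxides.

Step 17
Reactants: 24 2-{2,6-dihydroxy-3-[(3R)-3-hydroxy-3-phenylpropyl]-4-methoxyphenyl}-4-methoxy-5-methyl-1-benzofuran-6-ol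
Product: 25 (2S)-8-(6-hydroxy-4-methoxy-5-methyl-1-benzofuran-2-yl)-5-methoxy-2-phenyl-3,4-dihydro-2H-chromen-7-ol (CNP0000229.1)
Conditions: PPh3, DIAD, THF (0.01 M), 0 °C to rt
Reagents that add atoms: none
Why: Mitsunobu etherification, in which the benzylic alcohol is activated as its oxyphosphonium salt and displaced by the C8a phenoxide in an intramolecular SN2 reaction (6-exo-tet) with inversion, turning the (R) carbinol into the (2S) centre of ring C; only the C8a oxygen can reach the carbinol carbon, and high dilution disfavours intermolecular alkylation of the other phenols.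

**Compound list**

1 | (R)-3-chloro-1-phenylpropan-1-ol | ClCC[C@H](c1ccccc1)O | starting material
2 | (R)-tert-butyl(3-chloro-1-phenylpropoxy)diphenylsilane | ClCC[C@H](c1ccccc1)O[Si](c1ccccc1)(c1ccccc1)C(C)(C)C | intermediate
3 | (R)-tert-butyl(3-iodo-1-phenylpropoxy)diphenylsilane | ICC[C@H](c1ccccc1)O[Si](c1ccccc1)(c1ccccc1)C(C)(C)C | intermediate
4 | methyl acetoacetate | COC(=O)CC(C)=O | starting material
5 | methyl (5R)-2-acetyl-5-(tert-butyldiphenylsilyloxy)-5-phenylpentanoate (both C2 epimers) | COC(=O)C(CC[C@H](c1ccccc1)O[Si](c1ccccc1)(c1ccccc1)C(C)(C)C)C(C)=O | intermediate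
6 | methyl (2E)-2-[(3R)-3-(tert-butyldiphenylsilyloxy)-3-phenylpropyl]-3-methoxybut-2-enoate | COC(=O)/C(CC[C@H](c1ccccc1)O[Si](c1ccccc1)(c1ccccc1)C(C)(C)C)=C(/OC)C | intermediate
7 | N-methoxy-N-methylacetamide | CON(C)C(C)=O | starting material
8 | methyl (2E)-2-[(3R)-3-(tert-butyldiphenylsilyloxy)-3-phenylpropyl]-3-methoxy-5-oxohex-2-enoate | COC(=O)/C(CC[C@H](c1ccccc1)O[Si](c1ccccc1)(c1ccccc1)C(C)(C)C)=C(/OC)CC(C)=O | intermediate
9 | 2,4,6-trihydroxybenzaldehyde | O=Cc1c(O)cc(O)cc1O | starting material
10 | 2-hydroxy-4,6-bis(methoxymethoxy)benzaldehyde | COCOc1cc(O)c(C=O)c(OCOC)c1 | intermediate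
11 | ethyl 2-formyl-3,5-bis(methoxymethoxy)phenyl carbonate | CCOC(=O)Oc1cc(OCOC)cc(OCOC)c1C=O | intermediate (not isolated)
12 | 3,5-bis(methoxymethoxy)-2-methylphenol | COCOc1cc(O)c(C)c(OCOC)c1 | intermediate
13 | allyl bromide | C=CCBr | starting material
14 | 1-(allyloxy)-3,5-bis(methoxymethoxy)-2-methylbenzene | C=CCOc1cc(OCOC)cc(OCOC)c1C | intermediate
15 | 2-allyl-3,5-bis(methoxymethoxy)-6-methylphenol | C=CCc1c(O)c(C)c(OCOC)cc1OCOC | intermediate
16 | 1-allyl-2-methoxy-4,6-bis(methoxymethoxy)-3-methylbenzene | C=CCc1c(OC)c(C)c(OCOC)cc1OCOC | intermediate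
17 | 3-[2-methoxy-4,6-bis(methoxymethoxy)-3-methylphenyl]propane-1,2-diol (racemic) | OCC(O)Cc1c(OC)c(C)c(OCOC)cc1OCOC | intermediate (not isolated)
18 | 2-[2-methoxy-4,6-bis(methoxymethoxy)-3-methylphenyl]acetaldehyde | O=CCc1c(OC)c(C)c(OCOC)cc1OCOC | intermediate
19 | methyl (2E)-2-[(3R)-3-(tert-butyldiphenylsilyloxy)-3-phenylpropyl]-7-hydroxy-3-methoxy-8-[2-methoxy-4,6-bis(methoxymethoxy)-3-methylphenyl]-5-oxooct-2-enoate (both C7 epimers) | COC(=O)/C(CC[C@H](c1ccccc1)O[Si](c1ccccc1)(c1ccccc1)C(C)(C)C)=C(/OC)CC(=O)CC(O)Cc1c(OC)c(C)c(OCOC)cc1OCOC | intermediate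
20 | methyl (2E)-2-[(3R)-3-(tert-butyldiphenylsilyloxy)-3-phenylpropyl]-3-methoxy-8-[2-methoxy-4,6-bis(methoxymethoxy)-3-methylphenyl]-5,7-dioxooct-2-enoate | COC(=O)/C(CC[C@H](c1ccccc1)O[Si](c1ccccc1)(c1ccccc1)C(C)(C)C)=C(/OC)CC(=O)CC(=O)Cc1c(OC)c(C)c(OCOC)cc1OCOC | intermediate
21 | 1-{3-[(3R)-3-(tert-butyldiphenylsilyloxy)-3-phenylpropyl]-2,6-dihydroxy-4-methoxyphenyl}-2-[2-methoxy-4,6-bis(methoxymethoxy)-3-methylphenyl]ethanone | COc1cc(O)c(C(=O)Cc2c(OC)c(C)c(OCOC)cc2OCOC)c(O)c1CC[C@H](c1ccccc1)O[Si](c1ccccc1)(c1ccccc1)C(C)(C)C | intermediate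
22 | 1-{3-[(3R)-3-(tert-butyldiphenylsilyloxy)-3-phenylpropyl]-2,6-dihydroxy-4-methoxyphenyl}-2-(4,6-dihydroxy-2-methoxy-3-methylphenyl)ethanone | COc1cc(O)c(C(=O)Cc2c(OC)c(C)c(O)cc2O)c(O)c1CC[C@H](c1ccccc1)O[Si](c1ccccc1)(c1ccccc1)C(C)(C)C | intermediate (not isolated)
23 | 2-{3-[(3R)-3-(tert-butyldiphenylsilyloxy)-3-phenylpropyl]-2,6-dihydroxy-4-methoxyphenyl}-4-methoxy-5-methyl-1-benzofuran-6-ol | COc1cc(O)c(-c2cc3c(OC)c(C)c(O)cc3o2)c(O)c1CC[C@H](c1ccccc1)O[Si](c1ccccc1)(c1ccccc1)C(C)(C)C | intermediate
24 | 2-{2,6-dihydroxy-3-[(3R)-3-hydroxy-3-phenylpropyl]-4-methoxyphenyl}-4-methoxy-5-methyl-1-benzofuran-6-ol | COc1cc(O)c(-c2cc3c(OC)c(C)c(O)cc3o2)c(O)c1CC[C@H](c1ccccc1)O | intermediate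
25 | (2S)-8-(6-hydroxy-4-methoxy-5-methyl-1-benzofuran-2-yl)-5-methoxy-2-phenyl-3,4-dihydro-2H-chromen-7-ol (CNP0000229.1) | COc1cc(O)c(-c2cc3c(OC)c(C)c(O)cc3o2)c2c1CC[C@@H](c1ccccc1)O2 | target

**Step count and risks**

Total step count: 17. Longest linear sequence: 12 steps (from 9 through steps 6–11 and 12–17); the chain branch from 1 is 11 steps.

Steps most likely to fail:

1. Step 14 (Claisen closure of ring A). O-Acylation may win and the pyranone may fail to reopen, or methoxide may cleave the 1,3-diketone (retro-Claisen) before the ring closes. Fallback: ring A is taken from a preformed phloroglucinol and the carbonyl carbon is attached by directed metalation. Setting out from 3, commercial 1,3,5-trimethoxybenzene is lithiated (n-BuLi, TMEDA, THF, 0 °C) and alkylated with 3 to give (R)-tert-butyl(diphenyl)[1-phenyl-3-(2,4,6-trimethoxyphenyl)propoxy]silane F1. A second lithiation between two methoxy groups, transmetalation with CeCl3 and addition to aldehyde 18 would give the carbinol 1-{3-[(3R)-3-(tert-butyldiphenylsilyloxy)-3-phenylpropyl]-2,4,6-trimethoxyphenyl}-2-[2-methoxy-4,6-bis(methoxymethoxy)-3-methylphenyl]ethanol F2, and Dess–Martin oxidation the corresponding ethanone F3. BCl3 (CH2Cl2, −78 to 0 °C) should then remove, under chelation to the ketone, the two methyl groups ortho to the carbonyl group together with both MOM groups. This comes back to the route at 22, which methanolic HCl closes to 23 as in step 15.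

2. Step 12 (dianion aldol addition). Proton transfer from the enolisable arylacetaldehyde to the dianion, or self-condensation of the aldehyde, may compete with addition. Fallback: the ring D unit is delivered at the ketone oxidation level as a far less acidic amide. Setting out from 18, Pinnick oxidation (NaClO2, NaH2PO4, 2-methyl-2-butene, t-BuOH/H2O) would give 2-[2-methoxy-4,6-bis(methoxymethoxy)-3-methylphenyl]acetic acid F4, and coupling with N,O-dimethylhydroxylamine hydrochloride (EDC·HCl, i-Pr2NEt, CH2Cl2) its N-methoxy-N-methylamide F5. The dianion of 8 (LiN(i-Pr)2, THF, −78 °C) is acylated by F5 and the route is rejoined at 20, steps 12 and 13 being replaced.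

3. Step 17 (Mitsunobu closure of ring C). Intermolecular O-alkylation at the unhindered ring D phenol, or ionisation of the benzylic oxyphosphonium salt with elimination or erosion of configuration, may compete with the intramolecular displacement. Fallback: ring C is closed before the ring D phenols are set free. Setting out from 21, Bu4NF/AcOH would give 1-{2,6-dihydroxy-3-[(3R)-3-hydroxy-3-phenylpropyl]-4-methoxyphenyl}-2-[2-methoxy-4,6-bis(methoxymethoxy)-3-methylphenyl]ethanone F6. Mitsunobu closure (PPh3, DIAD, THF, high dilution) through the acidic, ketone-chelated C8a phenol, with ring D still fully protected, would give 1-[(2S)-7-hydroxy-5-methoxy-2-phenyl-3,4-dihydro-2H-chromen-8-yl]-2-[2-methoxy-4,6-bis(methoxymethoxy)-3-methylphenyl]ethanone F7. Methanolic HCl then removes the MOM groups and closes the furan, and the route is rejoined at 25.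

**Further compounds**

F1 | step 14 | (R)-tert-butyl(diphenyl)[1-phenyl-3-(2,4,6-trimethoxyphenyl)propoxy]silane | COc1cc(OC)c(CC[C@H](c2ccccc2)O[Si](c2ccccc2)(c2ccccc2)C(C)(C)C)c(OC)c1
F2 | step 14 | 1-{3-[(3R)-3-(tert-butyldiphenylsilyloxy)-3-phenylpropyl]-2,4,6-trimethoxyphenyl}-2-[2-methoxy-4,6-bis(methoxymethoxy)-3-methylphenyl]ethanol (both carbinol epimers) | COc1cc(OC)c(C(O)Cc2c(OC)c(C)c(OCOC)cc2OCOC)c(OC)c1CC[C@H](c1ccccc1)O[Si](c1ccccc1)(c1ccccc1)C(C)(C)C
F3 | step 14 | 1-{3-[(3R)-3-(tert-butyldiphenylsilyloxy)-3-phenylpropyl]-2,4,6-trimethoxyphenyl}-2-[2-methoxy-4,6-bis(methoxymethoxy)-3-methylphenyl]ethanone | COc1cc(OC)c(C(=O)Cc2c(OC)c(C)c(OCOC)cc2OCOC)c(OC)c1CC[C@H](c1ccccc1)O[Si](c1ccccc1)(c1ccccc1)C(C)(C)C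
F4 | step 12 | 2-[2-methoxy-4,6-bis(methoxymethoxy)-3-methylphenyl]acetic acid | OC(=O)Cc1c(OC)c(C)c(OCOC)cc1OCOC
F5 | step 12 | N-methoxy-2-[2-methoxy-4,6-bis(methoxymethoxy)-3-methylphenyl]-N-methylacetamide | CON(C)C(=O)Cc1c(OC)c(C)c(OCOC)cc1OCOC
F6 | step 17 | 1-{2,6-dihydroxy-3-[(3R)-3-hydroxy-3-phenylpropyl]-4-methoxyphenyl}-2-[2-methoxy-4,6-bis(methoxymethoxy)-3-methylphenyl]ethanone | COc1cc(O)c(C(=O)Cc2c(OC)c(C)c(OCOC)cc2OCOC)c(O)c1CC[C@H](c1ccccc1)O
F7 | step 17 | 1-[(2S)-7-hydroxy-5-methoxy-2-phenyl-3,4-dihydro-2H-chromen-8-yl]-2-[2-methoxy-4,6-bis(methoxymethoxy)-3-methylphenyl]ethanone | COc1cc(O)c(C(=O)Cc2c(OC)c(C)c(OCOC)cc2OCOC)c2c1CC[C@@H](c1ccccc1)O2
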